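## Retrosynthetic overview

1. Target 25 comes from the bis(hex-2-ynoate) 24 by twofold Lindlar semi-hydrogenation, and 24 from triol 22 by esterification of the two equatorial hydroxyls (O-3, O-9); the axial 8-OH stays free.
2. Triol 22 comes from trans-decalin 14, a C8 silyl enol ether with an angular formyl group (C14), by α-oxygenation at C9, epimerisation of C7 next to the C8 ketone, reduction at C8 and CHO → CH3.
3. Key disconnection: C6–C7 and C5–C10, by an intramolecular Diels–Alder reaction. The enabling feature is ring B (C5–C6–C7–C8–C9–C10): its vicinal oxygens on C8/C9, flanked by C7 and C10, are read as a C7=C8(OSi)–C9=C10 2-silyloxy diene, and the quaternary C5 with its methyl (held as CHO) plus C6 as an α-methylene aldehyde. The chain C1–C4 of ring A is the tether, so rings A and B form in one operation from the acyclic keto-enal 12.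
4. 12 comes from (Z)-hept-4-enal 1: asymmetric (Z)-crotylboration sets C3/C4, hydroboration–oxidation and α-methylenation build the dienophile, cross-metathesis with dienol 9 (from acrolein 8) and oxidation build the enone.

Key step: step 9

Remark on numbering: ring compounds carry eremophilane numbers (ring A = C1–C2–C3–C4–C5–C10, ring B = C5–C6–C7–C8–C9–C10, isopropenyl C11–C13 on C7, C14 on C5, C15 on C4; β = face of C14, α = face of H-10); the same numbers are used for the corresponding atoms of the open-chain precursors in the Why lines.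

Remark on step 1: the (+)-α-pinene-derived (Z)-crotylborane is taken to deliver the (4R)-carbinol, as it does with simple unbranched aliphatic aldehydes; if the sense were opposite, the antipodal borane would be used.

## Route

Step 1
Reactants: 1 (Z)-hept-4-enal
Product: 3 (3R,4R,7Z)-3-methyldeca-1,7-dien-4-ol, via borinate ester 2 (not isolated)
Conditions: cis-2-butene, KOtBu, n-BuLi, THF, −78 to −45 °C; (−)-Ipc2BOMe, −78 °C; BF3·OEt2; then 1, −78 °C; NaOH, H2O2, 0 °C to rt
Reagents that add atoms: (Z)-crotyldiisopinocampheylborane, C/C=C\CB([C@@H]1C[C@@H]2C[C@H]([C@H]1C)C2(C)C)[C@@H]1C[C@@H]2C[C@H]([C@H]1C)C2(C)C, made in the flask from cis-2-butene (C/C=C\C) and (−)-B-methoxydiisopinocampheylborane (COB([C@@H]1C[C@@H]2C[C@H]([C@H]1C)C2(C)C)[C@@H]1C[C@@H]2C[C@H]([C@H]1C)C2(C)C)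
Why: Reagent-controlled asymmetric (Z)-crotylboration through a closed chair transition state, in which the Z-crotyl geometry should give the syn C3/C4 relationship and the pinene-derived ligands the (3R,4R) absolute sense, while the internal Z-alkene is inert.

Step 2
Reactants: 3 (3R,4R,7Z)-3-methyldeca-1,7-dien-4-ol
Product: 4 (3R,4R,7Z)-4-(tert-butyldimethylsilyloxy)-3-methyldeca-1,7-diene
Conditions: TBSOTf, 2,6-lutidine, CH2Cl2, −78 to 0 °C
Reagents that add atoms: tert-butyldimethylsilyl triflate, CC(C)(C)[Si](C)(C)OS(=O)(=O)C(F)(F)F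
Why: Standard silylation of a secondary alcohol, needed so that the later C14 aldehyde cannot close to a lactol with O-3.

Step 3
Reactants: 4 (3R,4R,7Z)-4-(tert-butyldimethylsilyloxy)-3-methyldeca-1,7-diene
Product: 6 (3R,4R,7Z)-4-(tert-butyldimethylsilyloxy)-3-methyldec-7-en-1-ol, via B-alkyl-9-BBN adduct 5 (not isolated)
Conditions: 9-BBN (1.2 equiv), THF, 0 °C to rt; NaOH, H2O2, 0 °C
Reagents that add atoms: 9-borabicyclo[3.3.1]nonane, C1CC2CCCC(C1)B2 (boron stays only in 5); hydrogen peroxide, OO
Why: Anti-Markovnikov hydroboration–oxidation, in which 9-BBN should select the monosubstituted vinyl group over the internal Z-alkene by a wide margin.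

Step 4
Reactants: 6 (3R,4R,7Z)-4-(tert-butyldimethylsilyloxy)-3-methyldec-7-en-1-ol
Product: 7 (3R,4R,7Z)-4-(tert-butyldimethylsilyloxy)-3-methyldec-7-enal
Conditions: Dess–Martin periodinane, NaHCO3, CH2Cl2, 0 °C to rt
Reagents that add atoms: none
Why: Dess–Martin oxidation of a primary alcohol; the nearest stereocentre (C4) is β to the new carbonyl and cannot epimerise.

Step 5
Reactants: 8 acrolein
Product: 9 5-methylhexa-1,5-dien-3-ol (racemic)
Conditions: methallylmagnesium chloride, THF, −78 °C; aq. NH4Cl
Reagents that add atoms: methallylmagnesium chloride, C=C(C)C[Mg]Cl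
Why: 1,2-Addition of an allylic Grignard reagent to an enal; the carbinol centre is racemic because it is oxidised away in step 8.

Step 6
Reactants: 7 (3R,4R,7Z)-4-(tert-butyldimethylsilyloxy)-3-methyldec-7-enal; 9 5-methylhexa-1,5-dien-3-ol (3 equiv)
Product: 10 (3R,4R,7E)-4-(tert-butyldimethylsilyloxy)-9-hydroxy-3,11-dimethyldodeca-7,11-dienal (both C9 epimers)
Conditions: Hoveyda–Grubbs II catalyst (5 mol%), 1,4-benzoquinone (10 mol%), CH2Cl2, 40 °C
Reagents that add atoms: none
Why: Olefin cross-metathesis between the unhindered internal alkene and the vinyl group of the allylic alcohol should give the E-alkene with loss of but-1-ene, the 1,1-disubstituted isopropenyl group being inert; it is run before the methylene group of step 7 exists so that no ring-closing partner is present.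

Step 7
Reactants: 10 (3R,4R,7E)-4-(tert-butyldimethylsilyloxy)-9-hydroxy-3,11-dimethyldodeca-7,11-dienal
Product: 11 (3R,4R,7E)-4-(tert-butyldimethylsilyloxy)-9-hydroxy-3,11-dimethyl-2-methylidenedodeca-7,11-dienal (both C9 epimers)
Conditions: 37% aq. CH2O, pyrrolidine (10 mol%), propionic acid (10 mol%), i-PrOH, 45 °C
Reagents that add atoms: formaldehyde, C=O
Why: Amine-catalysed Mannich condensation–elimination (α-methylenation of an aldehyde) installs C6; it is done while C8 is still a carbinol, so no enolisable skipped enone is exposed to the amine.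

Step 8
Reactants: 11 (3R,4R,7E)-4-(tert-butyldimethylsilyloxy)-9-hydroxy-3,11-dimethyl-2-methylidenedodeca-7,11-dienal
Product: 12 (3R,4R,7E)-4-(tert-butyldimethylsilyloxy)-3,11-dimethyl-2-methylidene-9-oxododeca-7,11-dienal
Conditions: Dess–Martin periodinane, NaHCO3, CH2Cl2, 0 °C
Reagents that add atoms: none
Why: Buffered Dess–Martin oxidation of the secondary allylic alcohol should give the β,γ-unsaturated (skipped) enone without conjugation and leave the α-methylene aldehyde untouched.

Step 9
Reactants: 12 (3R,4R,7E)-4-(tert-butyldimethylsilyloxy)-3,11-dimethyl-2-methylidene-9-oxododeca-7,11-dienal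
Product: 14 trans-fused adduct 5β-formyl-4β-methyl-7β-isopropenyl-3α,8-bis(tert-butyldimethylsilyloxy)-Δ8-octalin (10α-H), via silyloxy triene 13 (not isolated)
Conditions: TBSOTf (1.2 equiv), Et3N (3 equiv), CH2Cl2, −78 to 0 °C; then toluene (0.01 M), BHT, rt to 60 °C
Reagents that add atoms: tert-butyldimethylsilyl triflate, CC(C)(C)[Si](C)(C)OS(=O)(=O)C(F)(F)F
Why: Soft enolisation removes the doubly activated C7–H between the ketone and the isopropenyl group and gives the cross-conjugated (Z)-2-silyloxy diene C7=C8(OTBS)–C9=C10, which on warming should undergo a concerted but asynchronous normal-demand intramolecular Diels–Alder reaction with the tethered 2-substituted acrolein C6=C5–CHO (nucleophilic diene terminus C7 to the enal β-carbon C6, C10 to the α-carbon C5). The closest known reaction type is the type-1 intramolecular Diels–Alder reaction of 1,7,9-decatrienes that carry a 2-silyloxy diene and an enal or enone dienophile. Ring B (C5–C10) is the cycloadduct ring, closed through a boat-like [4+2] transition state, and ring A (C1–C5, C10) closes at the same time through the four-carbon tether C1–C4 in a chair-like arrangement. At C5 and C10 the formyl group takes the endo position and the tether the exo position, which gives the trans ring fusion, and the dienophile face is fixed by the C3/C4 stereocentres, because only one chair tether keeps OTBS and the C4 methyl equatorial with H-4, not the methyl, in the plane of C5=C6 (A1,3 strain); at C7 the (Z)-enol ether places the isopropenyl group outside, so it ends cis to C1 (7β), a centre that step 11 corrects. The step needs regioselective enolisation towards C7 (secured by the higher acidity of the allylic α-CH2 over the γ-CH2 at C1) and periselectivity for the C7–C10 diene over the C12=C11–C7=C8 diene (secured by the tether, which can only span C5 and C10).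

Step 10
Reactants: 14 trans-fused adduct (silyl enol ether)
Product: 16 3α,9α-bis(tert-butyldimethylsilyloxy)-7β-isopropenyl-8-oxo trans-decalin-5β-carbaldehyde, via silyloxy epoxide 15 (not isolated)
Conditions: mCPBA (1.05 equiv), NaHCO3, CH2Cl2, −20 to 0 °C
Reagents that add atoms: 3-chloroperoxybenzoic acid, OOC(=O)c1cccc(Cl)c1
Why: Rubottom oxidation, in which the peracid should attack the electron-rich silyl enol ether (faster than the isopropenyl group or the hindered aldehyde) from the α-face, the β-face being blocked by the axial C14 formyl and the 7β-isopropenyl group, and the epoxide then opens with 1,4-silyl shift to set the 9α-oxygen.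

Step 11
Reactants: 16 7β-isopropenyl α-silyloxy ketone
Product: 17 3α,9α-bis(tert-butyldimethylsilyloxy)-7α-isopropenyl-8-oxo trans-decalin-5β-carbaldehyde
Conditions: DBU (0.2 equiv), toluene, 0 °C to rt, monitored; AcOH quench
Reagents that add atoms: none
Why: Base-mediated epimerisation through the C7 enolate should move the isopropenyl group from the axial 7β position (1,3-diaxial to C14) to the equatorial 7α position, kinetic α-reprotonation of the extended enolate returning the β,γ-unsaturated ketone, so the reaction is stopped before γ-protonation (conjugation) sets in.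

Step 12
Reactants: 17 7α-isopropenyl keto aldehyde
Product: 18 C14 (E)-tosylhydrazone of 17
Conditions: TsNHNH2 (1.1 equiv), 4 Å MS, THF, rt
Reagents that add atoms: p-toluenesulfonyl hydrazide, Cc1ccc(cc1)S(=O)(=O)NN
Why: Hydrazone condensation should take place only at the aldehyde, the C8 ketone being flanked by two substituted carbons.

Step 13
Reactants: 18 keto tosylhydrazone
Product: 19 8α-hydroxy tosylhydrazone (3α,9α-bis-OTBS, 7α-isopropenyl)
Conditions: L-Selectride (2.5 equiv), THF, −78 °C; aq. work-up
Reagents that add atoms: none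
Why: The bulky hydride should attack the 2,6-diequatorially substituted C8 ketone along the equatorial trajectory and give the axial 8α-alcohol, cis to O-9 and to the isopropenyl group, while the first equivalent only deprotonates the tosylhydrazone N–H.

Step 14
Reactants: 19 8α-hydroxy tosylhydrazone
Product: 21 3α,9α-bis(tert-butyldimethylsilyloxy)eremophil-11-en-8α-ol (7α-isopropenyl, 4β,5β-dimethyl, 10α-H), via N-boryl tosylhydrazine 20 (not isolated)
Conditions: catecholborane (3 equiv), CHCl3, 0 °C to rt; NaOAc·3H2O, 60 °C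
Reagents that add atoms: catecholborane, B1Oc2ccccc2O1 (boron stays only in 20)
Why: Caglioti-type deoxygenation (hydroboration of C=N, then acetate-induced loss of sulfinate and of N2 from the diazene) should turn the neopentyl CH=N into the C14 methyl group; with the isopropenyl group now equatorial, no alkene is within reach of C14 should the diazene fragment by a radical path.

Step 15
Reactants: 21 bis-silyl ether
Product: 22 eremophil-11-ene-3α,8α,9α-triol (7α-isopropenyl, 10α-H)
Conditions: TBAF, THF, 50 °C
Reagents that add atoms: none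
Why: Fluoride-mediated cleavage of both secondary TBS ethers.

Step 16
Reactants: 22 triol; 23 hex-2-ynoic acid (2.3 equiv)
Product: 24 eremophil-11-ene-3α,8α,9α-triol 3,9-bis(hex-2-ynoate)
Conditions: DCC (2.5 equiv), DMAP (0.2 equiv), CH2Cl2, −20 to 0 °C
Reagents that add atoms: none
Why: Steglich esterification should acylate the two equatorial secondary hydroxyls (O-3 and O-9) and leave the axial 8-OH, which is flanked by the C7 isopropenyl group and by C9; the ynoate is used so that no Z-alkene is exposed to the acylation conditions.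

Step 17
Reactants: 24 bis(hex-2-ynoate)
Product: 25 (1S,2R,3S,4aR,5R,6R,8aR)-2-hydroxy-4a,5-dimethyl-3-(prop-1-en-2-yl)decahydronaphthalene-1,6-diyl bis[(2Z)-hex-2-enoate] (CNP0420276.1)
Conditions: H2 (1 atm), Lindlar catalyst (Pd/CaCO3, Pb-poisoned), quinoline, EtOAc, rt, stopped after 2 equiv H2
Reagents that add atoms: none
Why: Lindlar semi-hydrogenation adds H2 syn to both conjugated alkynes and should give the two (Z)-enoates, while the 1,1-disubstituted isopropenyl alkene is not reduced on the poisoned catalyst.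

## Compound list

1 | (Z)-hept-4-enal | CC/C=C\CCC=O | starting material
2 | (3R,4R,7Z)-3-methyldeca-1,7-dien-4-yl diisopinocampheylborinate | C=C[C@@H](C)[C@H](OB([C@@H]1C[C@@H]2C[C@H]([C@H]1C)C2(C)C)[C@@H]1C[C@@H]2C[C@H]([C@H]1C)C2(C)C)CC/C=C\CC | intermediate
3 | (3R,4R,7Z)-3-methyldeca-1,7-dien-4-ol | C=C[C@@H](C)[C@H](O)CC/C=C\CC | intermediate
4 | (3R,4R,7Z)-4-(tert-butyldimethylsilyloxy)-3-methyldeca-1,7-diene | C=C[C@@H](C)[C@H](O[Si](C)(C)C(C)(C)C)CC/C=C\CC | intermediate
5 | 9-[(3R,4R,7Z)-4-(tert-butyldimethylsilyloxy)-3-methyldec-7-en-1-yl]-9-borabicyclo[3.3.1]nonane | C(C[C@@H](C)[C@H](O[Si](C)(C)C(C)(C)C)CC/C=C\CC)B1C2CCCC1CCC2 | intermediate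
6 | (3R,4R,7Z)-4-(tert-butyldimethylsilyloxy)-3-methyldec-7-en-1-ol | OCC[C@@H](C)[C@H](O[Si](C)(C)C(C)(C)C)CC/C=C\CC | intermediate
7 | (3R,4R,7Z)-4-(tert-butyldimethylsilyloxy)-3-methyldec-7-enal | O=CC[C@@H](C)[C@H](O[Si](C)(C)C(C)(C)C)CC/C=C\CC | intermediate
8 | acrolein | C=CC=O | starting material
9 | 5-methylhexa-1,5-dien-3-ol (racemic) | C=CC(O)CC(C)=C | intermediate
10 | (3R,4R,7E)-4-(tert-butyldimethylsilyloxy)-9-hydroxy-3,11-dimethyldodeca-7,11-dienal (C9 epimers) | O=CC[C@@H](C)[C@H](O[Si](C)(C)C(C)(C)C)CC/C=C/C(O)CC(C)=C | intermediate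
11 | (3R,4R,7E)-4-(tert-butyldimethylsilyloxy)-9-hydroxy-3,11-dimethyl-2-methylidenedodeca-7,11-dienal (C9 epimers) | O=CC(=C)[C@@H](C)[C@H](O[Si](C)(C)C(C)(C)C)CC/C=C/C(O)CC(C)=C | intermediate
12 | (3R,4R,7E)-4-(tert-butyldimethylsilyloxy)-3,11-dimethyl-2-methylidene-9-oxododeca-7,11-dienal | O=CC(=C)[C@@H](C)[C@H](O[Si](C)(C)C(C)(C)C)CC/C=C/C(=O)CC(C)=C | intermediate
13 | (3R,4R,7E,9Z)-4,9-bis(tert-butyldimethylsilyloxy)-3,11-dimethyl-2-methylidenedodeca-7,9,11-trienal | O=CC(=C)[C@@H](C)[C@H](O[Si](C)(C)C(C)(C)C)CC/C=C/C(O[Si](C)(C)C(C)(C)C)=C/C(C)=C | intermediate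
14 | trans-fused adduct: 5β-formyl-4β-methyl-7β-isopropenyl-3α,8-bis(tert-butyldimethylsilyloxy)-Δ8-octalin (10α-H) | C=C(C)[C@H]1C[C@]2(C=O)[C@@H](C)[C@H](O[Si](C)(C)C(C)(C)C)CC[C@H]2C=C1O[Si](C)(C)C(C)(C)C | intermediate
15 | 8α,9α-epoxide of 14 (8β-OTBS) | C=C(C)[C@H]1C[C@]2(C=O)[C@@H](C)[C@H](O[Si](C)(C)C(C)(C)C)CC[C@H]2[C@@H]3O[C@]13O[Si](C)(C)C(C)(C)C | intermediate
16 | 3α,9α-bis(tert-butyldimethylsilyloxy)-7β-isopropenyl-8-oxo trans-decalin-5β-carbaldehyde | C=C(C)[C@H]1C[C@]2(C=O)[C@@H](C)[C@H](O[Si](C)(C)C(C)(C)C)CC[C@H]2[C@H](O[Si](C)(C)C(C)(C)C)C1=O | intermediate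
17 | 3α,9α-bis(tert-butyldimethylsilyloxy)-7α-isopropenyl-8-oxo trans-decalin-5β-carbaldehyde | C=C(C)[C@@H]1C[C@]2(C=O)[C@@H](C)[C@H](O[Si](C)(C)C(C)(C)C)CC[C@H]2[C@H](O[Si](C)(C)C(C)(C)C)C1=O | intermediate
18 | C14 (E)-tosylhydrazone of 17 | C=C(C)[C@@H]1C[C@]2(/C=N/NS(=O)(=O)c3ccc(C)cc3)[C@@H](C)[C@H](O[Si](C)(C)C(C)(C)C)CC[C@H]2[C@H](O[Si](C)(C)C(C)(C)C)C1=O | intermediate
19 | 8α-hydroxy C14 tosylhydrazone | C=C(C)[C@@H]1C[C@]2(/C=N/NS(=O)(=O)c3ccc(C)cc3)[C@@H](C)[C@H](O[Si](C)(C)C(C)(C)C)CC[C@H]2[C@H](O[Si](C)(C)C(C)(C)C)[C@@H]1O | intermediate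
20 | N-catecholboryl tosylhydrazine with 8-O-catecholborate | C=C(C)[C@@H]1C[C@]2(CN(B3Oc4ccccc4O3)NS(=O)(=O)c3ccc(C)cc3)[C@@H](C)[C@H](O[Si](C)(C)C(C)(C)C)CC[C@H]2[C@H](O[Si](C)(C)C(C)(C)C)[C@@H]1OB1Oc2ccccc2O1 | intermediate
21 | 3α,9α-bis(tert-butyldimethylsilyloxy)eremophil-11-en-8α-ol | C=C(C)[C@@H]1C[C@]2(C)[C@@H](C)[C@H](O[Si](C)(C)C(C)(C)C)CC[C@H]2[C@H](O[Si](C)(C)C(C)(C)C)[C@@H]1O | intermediate
22 | eremophil-11-ene-3α,8α,9α-triol | C=C(C)[C@@H]1C[C@]2(C)[C@@H](C)[C@H](O)CC[C@H]2[C@H](O)[C@@H]1O | intermediate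
23 | hex-2-ynoic acid | CCCC#CC(=O)O | starting material
24 | eremophil-11-ene-3α,8α,9α-triol 3,9-bis(hex-2-ynoate) | C=C(C)[C@@H]1C[C@]2(C)[C@@H](C)[C@H](OC(=O)C#CCCC)CC[C@H]2[C@H](OC(=O)C#CCCC)[C@@H]1O | intermediate
25 | (1S,2R,3S,4aR,5R,6R,8aR)-2-hydroxy-4a,5-dimethyl-3-(prop-1-en-2-yl)decahydronaphthalene-1,6-diyl bis[(2Z)-hex-2-enoate] | C=C(C)[C@@H]1C[C@]2(C)[C@@H](C)[C@H](OC(=O)/C=C\CCC)CC[C@H]2[C@H](OC(=O)/C=C\CCC)[C@@H]1O | target

## Step count and risks

Total step count: 17. Longest linear sequence: 16 (steps 1–4 and 6–17).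

Steps most likely to fail:

Step 9 (key step). Several processes could erode it: loss of the α-methylene aldehyde to amine- or silyl-triflate-induced oligomerisation before cyclisation; a cycloaddition that needs a temperature at which the adduct's formyl group undergoes a carbonyl-ene reaction with the 1,3-diaxial isopropenyl group; and weak endo preference, which would lower the trans-fusion selectivity. The fallback sets out from 12 and returns at 14, and replaces the neutral silyloxy-diene cycloaddition by an anionic intramolecular double Michael addition. KHMDS (1.05 equiv, THF, −78 °C) should deprotonate C7 to the cross-conjugated potassium dienolate F1, which as a 2-oxido diene should add to the tethered enal well below 0 °C to give the regiodefined potassium Δ8-enolate F2. Quenching this enolate in the flask with TBSOTf should give silyl enol ether 14.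

Step 11. The same enolate that epimerises C7 can be protonated at the γ-carbon, which would move the isopropenyl double bond into conjugation with the ketone (isopropylidene enone), the thermodynamic sink. The fallback sets out from 16 and returns at 17, and replaces equilibration by irreversible kinetic protonation. TBSOTf/Et3N (CH2Cl2, 0 °C) should convert 16, and any conjugated enone already formed, into the extended silyl dienol ether F3 (C7=C8 and C11=C12). Treatment with CF3CO2H (1 equiv, CH2Cl2, −78 °C) should protonate the α-carbon C7 along the axial direction, as in the mild hydrolysis of dienol ethers to β,γ-unsaturated ketones, and give 17 with the isopropenyl group equatorial. Any 7β epimer would be recycled through F3.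

Step 16. Site selectivity could be lost through acylation of the axial 8-OH, through O-9 to O-8 acyl migration, or through incomplete acylation at the hindered O-9. The fallback sets out from 21 and returns at 24, and replaces kinetic selectivity by positional protection. The free 8α-OH of 21 would be protected with 4-methoxybenzyl trichloroacetimidate (La(OTf)3 cat., toluene) to give PMB ether F4. TBAF would then release the 3,9-diol F5, and exhaustive esterification with hex-2-ynoic acid (DCC, DMAP) would give the bis-ynoate PMB ether F6. DDQ (CH2Cl2, pH 7 buffer) would remove the PMB group to give 24.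

## Further compounds

F1 | step 9 | potassium (7E,9Z)-dienolate of 12 | O=CC(=C)[C@@H](C)[C@H](O[Si](C)(C)C(C)(C)C)CC/C=C/C([O-])=C/C(C)=C.[K+]
F2 | step 9 | potassium Δ8-enolate of the cycloadduct (8-oxido analogue of 14) | C=C(C)[C@H]1C[C@]2(C=O)[C@@H](C)[C@H](O[Si](C)(C)C(C)(C)C)CC[C@H]2C=C1[O-].[K+]
F3 | step 11 | extended silyl dienol ether: 3α,8,9α-tris(tert-butyldimethylsilyloxy)eremophila-7,11-dien-14-al | C=C(C)C=1C[C@]2(C=O)[C@@H](C)[C@H](O[Si](C)(C)C(C)(C)C)CC[C@H]2[C@H](O[Si](C)(C)C(C)(C)C)C=1O[Si](C)(C)C(C)(C)C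
F4 | step 16 | 8α-O-(4-methoxybenzyl) ether of 21 | C=C(C)[C@@H]1C[C@]2(C)[C@@H](C)[C@H](O[Si](C)(C)C(C)(C)C)CC[C@H]2[C@H](O[Si](C)(C)C(C)(C)C)[C@@H]1OCc1ccc(OC)cc1
F5 | step 16 | 8α-(4-methoxybenzyloxy)eremophil-11-ene-3α,9α-diol | C=C(C)[C@@H]1C[C@]2(C)[C@@H](C)[C@H](O)CC[C@H]2[C@H](O)[C@@H]1OCc1ccc(OC)cc1
F6 | step 16 | 8α-(4-methoxybenzyloxy)eremophil-11-ene-3α,9α-diyl bis(hex-2-ynoate) | C=C(C)[C@@H]1C[C@]2(C)[C@@H](C)[C@H](OC(=O)C#CCCC)CC[C@H]2[C@H](OC(=O)C#CCCC)[C@@H]1OCc1ccc(OC)cc1
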